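**Retrosynthetic overview**

1. Numbering: carbocycle C5–C10 (C5 isopropenyl, C6 lactone O–CH, C7 ring-fusion CH, C8 acyloxy CH, C9 CH2, C10 quaternary with methyl and vinyl), C11/C12 lactone carbons, C1 the vinyl CH. The strategy rests on oxygenated C8 and C1 standing 1,4 through C9 and quaternary C10 of this ring, the pattern two enol ethers (O–C8=C9 and O–C1=C10) leave when joined β-carbon to β-carbon.
2. Last disconnections: C11 acetate and C8 ester; the 6,12-lactone by translactonisation of an 8,12-lactone once O6 is freed by methylenation of a C1 lactol; C12 carbonyl by oxidation; C8 carbinol by reduction of the ketone released from the cyclisation product.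
3. Key disconnection: C9–C10 by anodic coupling of a bis(enol ether) whose two enol ether oxygens are tied back into rings (O6–C1=C10 as a 2,3-dihydrofuran, O12–C8=C9 as a 2-methylideneoxolane). No enol ether geometry is left open, and C1, held by O6, must end cis to the C5 isopropenyl.
4. Precursor: the dihydrofuran comes from a butenolide (ring-closing metathesis), isopropenyl 1,4-addition anti to C6 (sets C5), enolate triflation and reduction; the methylideneoxolane from methylenation of an oxolanone; C6/C7 from an anti aldol of that oxolanone enolate with acrolein; C11 from (S)-citramalic acid.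
5. Ring order: oxolanone (step 2), butenolide then dihydrofuran (steps 6–8), cyclohexane (step 10, the only carbocycle), 8,12-lactone (step 13), 6,12-lactone (step 15).

Key step: step 10

Remark: the acetal carbons made in step 10 (C1 and C8) are expected as epimer mixtures and are left without configuration in 17–22, since both lose their asymmetry later; minor diastereomers of steps 4, 7 and 12 are assumed to be removed by chromatography.

**Route**

Step 1
Reactants: 1 (S)-citramalic acid [(2S)-2-hydroxy-2-methylbutanedioic acid]
Product: 2 dimethyl (2S)-2-hydroxy-2-methylbutanedioate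
Conditions: MeOH, H2SO4 (cat.), reflux
Reagents that add atoms: methanol, CO
Why: Fischer esterification of both carboxyl groups; the tertiary carbinol carbon C11 is not involved.

Step 2
Reactants: 2 dimethyl (2S)-2-hydroxy-2-methylbutanedioate
Product: 4 (4S)-4-hydroxy-4-methyloxolan-2-one, via diol ester 3 (not isolated)
Conditions: BH3·SMe2, NaBH4 (cat.), THF, 0 °C → rt; MeOH quench; then TsOH (cat.), CH2Cl2, rt
Reagents that add atoms: none
Why: Hydroxyl-directed borane reduction should reduce only the ester next to the free hydroxyl (cyclic alkoxyborane), and acid-catalysed lactonisation of the 4-hydroxy ester follows; C11 keeps its configuration.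

Step 3
Reactants: 4 (4S)-4-hydroxy-4-methyloxolan-2-one
Product: 5 (4S)-4-methyl-4-(triethylsilyloxy)oxolan-2-one
Conditions: TESOTf, 2,6-lutidine, CH2Cl2, −78 → 0 °C
Reagents that add atoms: triethylsilyl trifluoromethanesulfonate, CC[Si](CC)(CC)OS(=O)(=O)C(F)(F)F
Why: Silylation of the tertiary alcohol with a silyl triflate and a hindered base; no stereocentre is touched.

Step 4
Reactants: 5 (4S)-4-methyl-4-(triethylsilyloxy)oxolan-2-one; 6 acrolein
Product: 8 (3S,4S)-3-[(1R)-1-hydroxyprop-2-en-1-yl]-4-methyl-4-(triethylsilyloxy)oxolan-2-one, via lithium enolate 7 (not isolated)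
Conditions: LiN(i-Pr)2, THF, −78 °C; then 6, −78 °C; aq. NH4Cl
Reagents that add atoms: none
Why: Aldol addition of the ring-locked (E)-lithium enolate through a closed chair (Zimmerman–Traxler) transition state should give the anti C6/C7 relationship, and the aldehyde should add to the enolate face opposite the C11 silyloxy group, so C7 and C6 are set from C11.

Step 5
Reactants: 8 aldol adduct; 9 methacryloyl chloride
Product: 10 (1R)-1-[(3S,4S)-4-methyl-2-oxo-4-(triethylsilyloxy)oxolan-3-yl]prop-2-en-1-yl 2-methylprop-2-enoate
Conditions: Et3N, DMAP (cat.), CH2Cl2, −20 → 0 °C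
Reagents that add atoms: none
Why: O-Acylation of the secondary allylic alcohol, kept cold so that the β-acyloxy lactone does not eliminate; no stereocentre changes.

Step 6
Reactants: 10 methacrylate
Product: 11 (3S,4S)-4-methyl-3-[(2R)-4-methyl-5-oxo-2,5-dihydrofuran-2-yl]-4-(triethylsilyloxy)oxolan-2-one
Conditions: second-generation Grubbs catalyst (5 mol %), toluene, 80 °C
Reagents that add atoms: none
Why: Ring-closing metathesis of the vinyl group onto the methacrylate forms the trisubstituted C5=C10 alkene of the α-methylbutenolide with loss of ethene; stereocentres are untouched.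

Step 7
Reactants: 11 butenolide; 12 isopropenylmagnesium bromide
Product: 14 (2R,3R)-4-methyl-2-[(3S,4S)-4-methyl-2-oxo-4-(triethylsilyloxy)oxolan-3-yl]-3-(prop-1-en-2-yl)-2,3-dihydrofuran-5-yl trifluoromethanesulfonate, via magnesium enolate 13 (not isolated)
Conditions: CuBr·SMe2 (10 mol %), THF, −78 → −40 °C; then PhNTf2, DMPU, −78 → 0 °C
Reagents that add atoms: N-phenylbis(trifluoromethanesulfonimide), O=S(=O)(N(c1ccccc1)S(=O)(=O)C(F)(F)F)C(F)(F)F
Why: Copper-catalysed conjugate addition of the alkenyl Grignard reagent to the butenolide should occur anti to the C6 substituent on the five-membered ring (sets C5, trans to C6–C7), and the regiodefined lactone enolate is O-sulfonylated to the ketene acetal triflate.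

Step 8
Reactants: 14 ketene acetal triflate
Product: 15 (3S,4S)-4-methyl-3-[(2R,3R)-4-methyl-3-(prop-1-en-2-yl)-2,3-dihydrofuran-2-yl]-4-(triethylsilyloxy)oxolan-2-one
Conditions: Pd(OAc)2 (5 mol %), PPh3, Bu3N, HCO2H, DMF, 40 °C
Reagents that add atoms: none
Why: Palladium-catalysed formate reduction of the enol triflate replaces OTf by H and leaves the ring C1=C10 enol ether, whose geometry is fixed by the ring; the other lactone is inert.

Step 9
Reactants: 15 dihydrofuran lactone
Product: 16 (2R,3R)-4-methyl-2-[(3R,4S)-4-methyl-2-methylidene-4-(triethylsilyloxy)oxolan-3-yl]-3-(prop-1-en-2-yl)-2,3-dihydrofuran (bis(enol ether), key-step precursor)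
Conditions: Cp2TiMe2, toluene, 65 °C, dark; filtration through basic alumina
Reagents that add atoms: dimethyltitanocene (Cp2TiMe2), [Ti+4].[CH3-].[CH3-].c1cc[cH-]c1.c1cc[cH-]c1
Why: Petasis methylenation converts the only carbonyl group left (the oxolanone) into the exocyclic C8=C9 enol ether under non-basic conditions, so C7 should not epimerise (its descriptor changes by priority only).

Step 10
Reactants: 16 bis(enol ether)
Product: 17 tricyclic bis(acetal): cyclohexane C5–C10 bridged from C6 to C10 by O6–C1H(OMe) (C1 cis to the C5 isopropenyl; C10 methyl on the other face) and fused at C7–C8 to a 2-methoxyoxolane (OMe and O12 on C8)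
Conditions: reticulated vitreous carbon anode, Pt cathode, undivided cell, constant current (8 mA, 2.2 F/mol), 0.1 M LiClO4, MeOH/THF (1:4), 2,6-lutidine, rt
Reagents that add atoms: methanol, CO
Why: One-electron oxidation of the more electron-rich trisubstituted dihydrofuran at the anode gives an enol ether radical cation whose β-carbon C10 is attacked by the β-carbon C9 of the methylideneoxolane; a second electron transfer follows and methanol traps the two oxocarbenium ions at C1 and C8. The closest known reaction type is the intramolecular anodic coupling of two enol ethers (bis(enol ether) substrates) to bis-acetals of 1,4-dicarbonyl compounds with formation of quaternary carbons, bridged bicycles included. The cyclohexane C5–C10 closes in a 6-exo-trig mode with respect to C1=C10 (C8=C9 ends inside the ring) through a chair in which the oxolane holds the C7–C11 bond equatorial. The new stereocentre C10 is set by the tether: C1 stays bonded to O6, so it must end syn to O6 across C6/C10 and hence cis to the C5 isopropenyl, and C9 can reach only the dihydrofuran face that carries C7. The step needs C–C bond formation to outrun allylic deprotonation of the radical cation (drift towards a furan) and solvent capture, and it must spare the isopropenyl group; the rigid substrate holds C9 over C10, 2,6-lutidine at low current density keeps the medium non-acidic, and the enol ethers are oxidised well below the potential of a 1,1-disubstituted alkene.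

Step 11
Reactants: 17 bis(acetal)
Product: 18 hydroxy ketone (C8 ketone; C12 primary alcohol; C1 methyl acetal bridge kept; in equilibrium with its C8/O12 hemiketal)
Conditions: PPTS (cat.), acetone/H2O (10:1), 0 °C → rt
Reagents that add atoms: water, O
Why: Acid-catalysed hydrolysis of the ketone-derived mixed ketal at C8 (tertiary oxocarbenium ion) should be much faster than that of the aldehyde-derived bridged acetal at C1, which stays on as protection.

Step 12
Reactants: 18 hydroxy ketone
Product: 19 diol ((8R) equatorial C8–OH trans to the C7 side chain; C12–OH)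
Conditions: SmI2, THF/H2O, 0 °C
Reagents that add atoms: none
Why: Single-electron (ketyl) reduction should give the thermodynamically preferred equatorial alcohol, because the ketyl settles with its oxygen equatorial, away from the O6–C1 bridge, and is protonated on the axial face; a hydride reagent would instead attack anti to the bridge and give the axial epimer.

Step 13
Reactants: 19 diol
Product: 20 8,12-lactone (trans-fused O8–C12(=O)–C11–C7 ring; C1 methyl acetal bridge and C11–OSiEt3 kept)
Conditions: TEMPO (cat.), PhI(OAc)2, CH2Cl2, rt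
Reagents that add atoms: none
Why: Oxidative lactonisation: the nitroxyl-catalysed oxidation takes the primary alcohol to the aldehyde, which forms a lactol with the only free secondary hydroxyl (O8) and is oxidised on to the γ-lactone; this installs the C12 carbonyl and parks O8.

Step 14
Reactants: 20 8,12-lactone
Product: 22 lactol (C1–OH bridged to O6; 8,12-lactone; free C11–OH), via desilylated acetal 21 (not isolated)
Conditions: HF·pyridine, THF, 0 °C → rt; then 2 M HCl, rt
Reagents that add atoms: water, O
Why: Fluoride-mediated cleavage of the tertiary silyl ether, then acid-catalysed hydrolysis of the bridged methyl acetal to the lactol; no stereocentre of the skeleton is involved.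

Step 15
Reactants: 22 lactol
Product: 24 (5R,6R,7S,8R,10S,11S)-6,12-lactone diol (C10 vinyl; free C8–OH and C11–OH), via vinyl 8,12-lactone 23 (not isolated)
Conditions: Ph3PCH3Br, KOtBu, THF, 0 → 50 °C; aq. NH4Cl
Reagents that add atoms: methyltriphenylphosphonium bromide, C[P+](c1ccccc1)(c1ccccc1)c1ccccc1.[Br-]
Why: Wittig methylenation of the aldehyde tautomer of the lactol makes the vinyl group, and the C6 alkoxide set free should translactonise onto C12 to give the cis-fused 6,12-lactone, expected to be favoured over the trans-fused 8,12-isomer.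

Step 16
Reactants: 24 lactone diol; 25 3-methylbut-3-enoic acid
Product: 26 C8 3-methylbut-3-enoate (free C11–OH)
Conditions: DCC, DMAP (cat.), CH2Cl2, 0 °C
Reagents that add atoms: none
Why: Steglich esterification, selective for the secondary C8–OH over the tertiary α-hydroxy lactone OH; catalytic DMAP at 0 °C should keep the β,γ-double bond out of conjugation.

Step 17
Reactants: 26 C8 ester
Product: 27 target CNP0106639.1
Conditions: Ac2O, Sc(OTf)3 (cat.), MeCN, −20 °C
Reagents that add atoms: acetic anhydride, CC(=O)OC(C)=O
Why: Lewis-acid-catalysed acylation of the hindered tertiary alcohol; the C11–O bond is not broken, so configuration is retained, and the conditions should not isomerise the β,γ-unsaturated ester.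

**Compound list**

1 | (S)-citramalic acid | C[C@](O)(CC(=O)O)C(=O)O | starting material
2 | dimethyl (2S)-2-hydroxy-2-methylbutanedioate | C[C@](O)(CC(=O)OC)C(=O)OC | intermediate
3 | methyl (3S)-3,4-dihydroxy-3-methylbutanoate | C[C@](O)(CC(=O)OC)CO | intermediate (not isolated)
4 | (4S)-4-hydroxy-4-methyloxolan-2-one | C[C@]1(O)CC(=O)OC1 | intermediate
5 | (4S)-4-methyl-4-(triethylsilyloxy)oxolan-2-one | C[C@]1(O[Si](CC)(CC)CC)CC(=O)OC1 | intermediate
6 | acrolein | C=CC=O | starting material
7 | lithium enolate of 5 | C[C@]1(O[Si](CC)(CC)CC)C=C(O[Li])OC1 | intermediate (not isolated)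
8 | (3S,4S)-3-[(1R)-1-hydroxyprop-2-en-1-yl]-4-methyl-4-(triethylsilyloxy)oxolan-2-one | C=C[C@@H](O)[C@@H]1C(=O)OC[C@@]1(C)O[Si](CC)(CC)CC | intermediate
9 | methacryloyl chloride | CC(=C)C(=O)Cl | starting material
10 | (1R)-1-[(3S,4S)-4-methyl-2-oxo-4-(triethylsilyloxy)oxolan-3-yl]prop-2-en-1-yl 2-methylprop-2-enoate | C=C[C@@H](OC(=O)C(C)=C)[C@@H]1C(=O)OC[C@@]1(C)O[Si](CC)(CC)CC | intermediate
11 | (3S,4S)-4-methyl-3-[(2R)-4-methyl-5-oxo-2,5-dihydrofuran-2-yl]-4-(triethylsilyloxy)oxolan-2-one | CC1=C[C@@H](OC1=O)[C@@H]2C(=O)OC[C@@]2(C)O[Si](CC)(CC)CC | intermediate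
12 | isopropenylmagnesium bromide | CC(=C)[Mg]Br | starting material
13 | bromomagnesium enolate of the 1,4-adduct | CC1=C(O[Mg]Br)O[C@H]([C@@H]1C(C)=C)[C@@H]2C(=O)OC[C@@]2(C)O[Si](CC)(CC)CC | intermediate (not isolated)
14 | ketene acetal triflate (name as in step 7) | CC1=C(OS(=O)(=O)C(F)(F)F)O[C@H]([C@@H]1C(C)=C)[C@@H]2C(=O)OC[C@@]2(C)O[Si](CC)(CC)CC | intermediate
15 | (3S,4S)-4-methyl-3-[(2R,3R)-4-methyl-3-(prop-1-en-2-yl)-2,3-dihydrofuran-2-yl]-4-(triethylsilyloxy)oxolan-2-one | CC1=CO[C@H]([C@@H]1C(C)=C)[C@@H]2C(=O)OC[C@@]2(C)O[Si](CC)(CC)CC | intermediate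
16 | (2R,3R)-4-methyl-2-[(3R,4S)-4-methyl-2-methylidene-4-(triethylsilyloxy)oxolan-3-yl]-3-(prop-1-en-2-yl)-2,3-dihydrofuran | CC1=CO[C@H]([C@@H]1C(C)=C)[C@@H]2C(=C)OC[C@@]2(C)O[Si](CC)(CC)CC | intermediate (key-step precursor)
17 | tricyclic bis(acetal), C1 and C8 epimer mixture | COC1O[C@@H]2[C@H](C(C)=C)[C@@]1(C)CC3(OC)OC[C@@](C)(O[Si](CC)(CC)CC)[C@H]23 | intermediate (key-step product)
18 | hydroxy ketone (C8 ketone, C12–OH, C1 methyl acetal) | COC1O[C@@H]2[C@H](C(C)=C)[C@@]1(C)CC(=O)[C@@H]2[C@@](C)(CO)O[Si](CC)(CC)CC | intermediate
19 | diol ((8R)-C8–OH, C12–OH) | COC1O[C@@H]2[C@H](C(C)=C)[C@@]1(C)C[C@@H](O)[C@@H]2[C@@](C)(CO)O[Si](CC)(CC)CC | intermediate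
20 | 8,12-lactone with C1 methyl acetal and C11–OSiEt3 | COC1O[C@@H]2[C@H](C(C)=C)[C@@]1(C)C[C@H]3OC(=O)[C@@](C)(O[Si](CC)(CC)CC)[C@H]23 | intermediate
21 | 8,12-lactone with C1 methyl acetal and free C11–OH | COC1O[C@@H]2[C@H](C(C)=C)[C@@]1(C)C[C@H]3OC(=O)[C@@](C)(O)[C@H]23 | intermediate (not isolated)
22 | C1 lactol of the 8,12-lactone | OC1O[C@@H]2[C@H](C(C)=C)[C@@]1(C)C[C@H]3OC(=O)[C@@](C)(O)[C@H]23 | intermediate
23 | C10-vinyl 8,12-lactone with free C6–OH | C=C[C@]1(C)C[C@H]2OC(=O)[C@@](C)(O)[C@@H]2[C@H](O)[C@@H]1C(=C)C | intermediate (not isolated)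
24 | (5R,6R,7S,8R,10S,11S)-6,12-lactone with free C8–OH and C11–OH | C=C[C@]1(C)C[C@@H](O)[C@H]2[C@H](OC(=O)[C@@]2(C)O)[C@@H]1C(=C)C | intermediate
25 | 3-methylbut-3-enoic acid | CC(=C)CC(=O)O | starting material
26 | C8 3-methylbut-3-enoate with free C11–OH | C=C[C@]1(C)C[C@@H](OC(=O)CC(=C)C)[C@H]2[C@H](OC(=O)[C@@]2(C)O)[C@@H]1C(=C)C | intermediate
27 | CNP0106639.1 | C=C[C@]1(C)C[C@@H](OC(=O)CC(=C)C)[C@H]2[C@H](OC(=O)[C@@]2(C)OC(C)=O)[C@@H]1C(=C)C | target

**Step count and risks**

Total step count: 17. Longest linear sequence: 17 steps (from 1).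

Steps most likely to fail:

1. Step 10. The radical cation may be deprotonated at the allylic C5–H (drift towards aromatisation of the dihydrofuran) or captured by methanol before the bridged six-membered ring closes. The fallback sets out from 15. Iodomethyllithium (CH2I2, MeLi, THF, −78 °C) should open the oxolanone once to give iodomethyl ketone F1. An iodine-atom-transfer radical cyclisation (Et3B, air, benzene, rt) then lets the electrophilic C9 radical add to C10 of the dihydrofuran (6-exo, same tether control at C10) and gives the C1 iodo ether F2. Methanolysis in the same flask (MeOH, 2,6-lutidine) gives the methyl acetal, and the route is rejoined at 18.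

2. Step 7. The 1,4-addition to the α-substituted butenolide may be sluggish, or the enolate may be sulfonylated on carbon or the ketene acetal triflate hydrolysed on handling. The fallback sets out from 8. Acid-catalysed transacetalisation with methacrolein dimethyl acetal (PPTS, benzene) gives mixed acetal F3, and ring-closing metathesis (second-generation Grubbs catalyst) gives 2-methoxy-3-methyl-2,5-dihydrofuran F4. Isopropenylcopper–BF3 (from 12, CuBr·SMe2, BF3·OEt2, THF, −78 °C) should then displace methoxide in an SN2′ reaction at C5, anti to the C6 substituent. The route is rejoined at 15.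

3. Step 12. Facial selectivity may be poor, with hydrogen delivered from the open face to give the axial C8 alcohol. The fallback sets out from 18. NaBH4 (MeOH, 0 °C) should give the axial alcohol F5 cleanly by attack anti to the O6–C1 bridge. Meerwein–Ponndorf–Verley/Oppenauer equilibration (Al(OiPr)3, i-PrOH/toluene, cat. acetone, 80 °C) should then epimerise it to the more stable equatorial alcohol. The route is rejoined at 19.

Further compounds
F1 | step 10 | iodomethyl ketone (C8(=O)CH2I, free C12–OH, dihydrofuran intact) | CC1=CO[C@H]([C@@H]1C(C)=C)[C@H](C(=O)CI)[C@@](C)(CO)O[Si](CC)(CC)CC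
F2 | step 10 | cyclised C1 iodo ether (C8 ketone, C12–OH) | IC1O[C@@H]2[C@H](C(C)=C)[C@@]1(C)CC(=O)[C@@H]2[C@@](C)(CO)O[Si](CC)(CC)CC
F3 | step 7 | mixed methacrolein acetal of 8 | C=C[C@@H](OC(OC)C(C)=C)[C@@H]1C(=O)OC[C@@]1(C)O[Si](CC)(CC)CC
F4 | step 7 | 2-methoxy-3-methyl-2,5-dihydrofuran carrying the oxolanone at C6 | COC1O[C@H](C=C1C)[C@@H]2C(=O)OC[C@@]2(C)O[Si](CC)(CC)CC
F5 | step 12 | axial (8S) epimer of diol 19 | COC1O[C@@H]2[C@H](C(C)=C)[C@@]1(C)C[C@H](O)[C@@H]2[C@@](C)(CO)O[Si](CC)(CC)CC
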